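**Retrosynthetic overview**

1. Bought materials: racemic naringenin 1 (rings A and B ready-made) and geranyl bromide 2; nothing else supplies carbon.
2. 1 is used as a masked naringenin chalcone 3: alkaline retro-oxa-Michael opening of ring C erases the racemic centre.
3. Geranyl disconnection (ring A C3'–C1''): in 3 the two free ring A carbons are equivalent, so C-geranylation in the same flask gives one chalcone, 4 (prenylation at the chalcone stage, as in hop flavonoid biosynthesis).
4. Key disconnection of target 5 is O1–C2: ring C is closed last from unprotected 4 by a chalcone-isomerase-like asymmetric 6-endo oxa-Michael addition that fixes C2 (S) and 6- versus 8-geranyl in one event.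
5. Ring order: rings A and B are bought; ring C is opened once and re-formed in the final step, the only ring-forming step.

The thiourea pseudoenantiomer in step 2 is chosen to deliver the (2S) product; the sense is checked on the first run (chiral HPLC, CD).

**Route**

Step 1
Reactants: 1 (±)-naringenin; 2 geranyl bromide
Product: 4 3'-geranylchalconaringenin (3'-geranyl-2',4',6',4-tetrahydroxy-(E)-chalcone), via naringenin chalcone 3 (not isolated)
Conditions: degassed 10% aq. KOH (6 equiv per 1), Ar, rt, 30 min; then 2 (0.7 equiv per 1), 0 °C → rt, 4 h; then ice-cold 2 M HCl to pH 3, EtOAc, fast chromatography (unreacted 1 recovered)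
Reagents that add atoms: geranyl bromide (2), CC(C)=CCC/C(C)=C/CBr
Why: Aqueous alkali opens the 5-hydroxyflavanone by E1cB retro-oxa-Michael elimination to the chalcone polyphenolate 3 (the racemic centre disappears), whose phloroglucinol-type ring A is C-allylated by SN2 attack on the primary allylic bromide (water favours C- over O-alkylation, the two free ring A carbons are equivalent so one regioisomer forms, and the 2E olefin is untouched), and cold acidification releases the chalcone before it can reclose; reaction types: base-induced flavanone–chalcone ring opening and aqueous-alkali C-prenylation of polyphenolates.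

Step 2
Reactants: 4 3'-geranylchalconaringenin
Product: 5 Bonannione A [(2S)-6-geranylnaringenin]
Conditions: N-[3,5-bis(trifluoromethyl)phenyl]thiourea of 9-amino-9-deoxy-epi-quinidine or 9-amino-9-deoxy-epi-quinine (10 mol %, pseudoenantiomer giving 5), PhCl–THF 9:1 (0.05 M), −20 °C, Ar, dark, to ca. 90% conversion; then cold 0.5 M HCl wash, chromatography
Reagents that add atoms: none
Why: Proposed new method: a small-molecule chalcone isomerase mimic in which the quinuclidine nitrogen takes the proton of the exposed 6'-OH (the 2'-OH is buttressed by the geranyl group into a strong hydrogen bond to C=O and is shielded from the bulky catalyst), the thiourea N–H bonds hold the enone carbonyl, and the ion-paired phenoxide adds 6-endo-trig to the Si face of C-β, so one kinetically controlled event closes ring C through the unflanked oxygen (6- rather than 8-geranyl) and sets C2 as S; the closest known reaction types are the cinchona-thiourea-catalysed enantioselective oxa-Michael cyclisation of activated 2'-hydroxychalcones (alkylidene β-keto esters) and the quinine-catalysed cyclisation of phloroglucinol-derived o-enoyl phenols to chromanones, and 2',6'-dihydroxychalcones are the chalcone class that cyclises most readily.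

**Compound list**

1 | (±)-naringenin, (2RS)-5,7-dihydroxy-2-(4-hydroxyphenyl)-2,3-dihydro-4H-chromen-4-one (racemate) | O=C1CC(c2ccc(O)cc2)Oc2cc(O)cc(O)c12 | starting material
2 | geranyl bromide, (2E)-1-bromo-3,7-dimethylocta-2,6-diene | CC(C)=CCC/C(C)=C/CBr | starting material
3 | naringenin chalcone, (2E)-3-(4-hydroxyphenyl)-1-(2,4,6-trihydroxyphenyl)prop-2-en-1-one (in the flask as its potassium polyphenolate) | O=C(/C=C/c1ccc(O)cc1)c1c(O)cc(O)cc1O | intermediate
4 | 3'-geranylchalconaringenin, (2E)-1-{3-[(2E)-3,7-dimethylocta-2,6-dien-1-yl]-2,4,6-trihydroxyphenyl}-3-(4-hydroxyphenyl)prop-2-en-1-one | CC(C)=CCC/C(C)=C/Cc1c(O)cc(O)c(C(=O)/C=C/c2ccc(O)cc2)c1O | intermediate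
5 | Bonannione A, (2S)-6-[(2E)-3,7-dimethylocta-2,6-dien-1-yl]-5,7-dihydroxy-2-(4-hydroxyphenyl)-2,3-dihydro-4H-chromen-4-one | CC(C)=CCC/C(C)=C/Cc1c(O)cc2c(c1O)C(=O)C[C@@H](c1ccc(O)cc1)O2 | target

**Step count, longest sequence, risks and fallbacks**

Total step count: 2 (one intermediate, 3, is not isolated). Longest linear sequence: 2 steps from 1. The route has only two steps, so both are named, and step 2 is named twice, once for each of its two independent ways of failing.

Most likely to fail is step 2 in its enantiocontrol. The enone of 4 is unactivated and electron-rich, and the amine catalyst can also reopen the product, so the ee may be only moderate or may erode if the reaction is left too long. The fallback replaces asymmetric catalysis by resolution with recycling. It sets out from 4, which is closed without chiral control (NaOAc, EtOH, 60 °C) to racemic 6-geranylnaringenin F1. F1 is resolved by preparative SFC on an amylose tris(3,5-dimethylphenylcarbamate) phase; the (2S) band is 5, where the fallback rejoins the route. The other band, (2R)-6-geranylnaringenin F2, is reopened with 10% aq. KOH and cold HCl and returned to the pool of 4.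

Second is step 2 in its regiocontrol. Closure through the geranyl-flanked 2'-OH would give the 8-geranyl isomer, and the preference for the unflanked oxygen rests on a steric and hydrogen-bond argument, not on precedent with this substrate. The fallback replaces single-pass selection by a closed recycling loop through the chalcone. It sets out from 4: after the catalytic closure the regioisomer 8-geranylnaringenin F3 is separated from 5 on silica and reopened by alkaline retro-oxa-Michael reaction (10% aq. KOH, rt, then cold 2 M HCl). This erases both its regiochemistry and its C2 configuration, and the fallback comes back to the route at 4 for another pass.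

Third is step 1 in its C-geranylation stage. The chalcone polyphenolate may alkylate on the ring B oxygen, over-alkylate on ring A, or suffer retro-aldol cleavage, leaving little 4. The fallback builds the chalcone by aldol condensation instead of alkylating it. It sets out from 2, which C-alkylates purchased 2,4,6-trihydroxyacetophenone (10% aq. KOH, 0 °C → rt) to 3-geranyl-2,4,6-trihydroxyacetophenone F4. Chloromethyl methyl ether (MOMCl, 2.2 equiv) with i-Pr2NEt in CH2Cl2 protects the two unchelated phenols to give 3-geranyl-2-hydroxy-4,6-bis(methoxymethoxy)acetophenone F5. Claisen–Schmidt condensation with purchased 4-(methoxymethoxy)benzaldehyde (KOH, EtOH–H2O, rt) gives 3'-geranyl-2'-hydroxy-4,4',6'-tris(methoxymethoxy)chalcone F6. Removal of the three acetals (3 M HCl, MeOH, rt) brings the fallback back to the route at 4.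

**Further compounds**

F1 | step 2 | racemic 6-geranylnaringenin, (2RS)-6-[(2E)-3,7-dimethylocta-2,6-dien-1-yl]-5,7-dihydroxy-2-(4-hydroxyphenyl)-2,3-dihydro-4H-chromen-4-one | CC(C)=CCC/C(C)=C/Cc1c(O)cc2c(c1O)C(=O)CC(c1ccc(O)cc1)O2
F2 | step 2 | (2R)-6-geranylnaringenin | CC(C)=CCC/C(C)=C/Cc1c(O)cc2c(c1O)C(=O)C[C@H](c1ccc(O)cc1)O2
F3 | step 2 | 8-geranylnaringenin, 8-[(2E)-3,7-dimethylocta-2,6-dien-1-yl]-5,7-dihydroxy-2-(4-hydroxyphenyl)-2,3-dihydro-4H-chromen-4-one (C2 configuration immaterial, erased on reopening) | CC(C)=CCC/C(C)=C/Cc1c(O)cc(O)c2c1OC(c1ccc(O)cc1)CC2=O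
F4 | step 1 | 3-geranyl-2,4,6-trihydroxyacetophenone, 1-{3-[(2E)-3,7-dimethylocta-2,6-dien-1-yl]-2,4,6-trihydroxyphenyl}ethan-1-one | CC(C)=CCC/C(C)=C/Cc1c(O)cc(O)c(C(C)=O)c1O
F5 | step 1 | 3-geranyl-2-hydroxy-4,6-bis(methoxymethoxy)acetophenone | CC(C)=CCC/C(C)=C/Cc1c(OCOC)cc(OCOC)c(C(C)=O)c1O
F6 | step 1 | 3'-geranyl-2'-hydroxy-4,4',6'-tris(methoxymethoxy)chalcone, (2E)-enone | CC(C)=CCC/C(C)=C/Cc1c(OCOC)cc(OCOC)c(C(=O)/C=C/c2ccc(OCOC)cc2)c1O
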